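**Retrosynthetic overview**
- The target is opened at C11=C12: an E-selective Horner–Wadsworth–Emmons reaction joins a silyl-protected decalin aldehyde (C1–C11) with an allylic phosphonate (C12–C16) made from L-serine.
- The aldehyde comes from a Δ5-7-ketone: C8 is built by two enolate steps (MeI, then an oxaziridine), C7 by Luche reduction, C5/C6 by hydroboration.
- The Δ5-7-ketone comes from an octalone by gem-dimethylation with deconjugation, Criegee degradation of an isopropenyl group and Wolff–Kishner reduction.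
- The octalone comes from a Robinson annulation whose intramolecular aldol condensation closes ring A.
- Ring order: ring B is taken preformed from (S)-carvone (it relays all ring stereochemistry); ring A is closed second by the aldol.

Convention used below: decalin positions follow drimane/labdane numbering (ring A = C1–C5, C10; ring B = C5–C10; C11 on C9; methyl on C8); α/β mean below/above the ring with the C10 methyl β.

**Core (steps 1–13)**

Step 1
Reactants: 1 (S)-(+)-carvone; 2 benzyl chloromethyl ether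
Product: 5 (3S,5S)-3-(benzyloxymethyl)-2-methyl-5-(prop-1-en-2-yl)cyclohexan-1-one (3,5-trans; C2 epimers), via (benzyloxymethyl)magnesium chloride 3 (not isolated), via trimethylsilyl enol ether 4 (not isolated)
Conditions: 2, Mg, HgCl2 (cat.), THF, −10 °C; CuBr·SMe2 (10 mol %), Me3SiCl, 1, THF, −78 → −40 °C; 1 M HCl
Reagents that add atoms: none
Why: Copper-catalysed 1,4-addition of the Grignard reagent (accelerated by Me3SiCl) occurs anti to the isopropenyl group by axial attack on the enone half-chair, so the carvone stereocentre fixes C9 (future 9β-CH2O group).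

Step 2
Reactants: 5; 6 methyl vinyl ketone
Product: 9 9β-(benzyloxymethyl)-7α-isopropenyl-10β-methyl-Δ4-octalin-3-one, via 1,5-diketone Michael adduct 7 (not isolated), via bicyclic ketol 8 (not isolated)
Conditions: KOH (0.1 equiv), EtOH, 0 → 25 °C; then KOH (1 equiv), 78 °C
Reagents that add atoms: none
Why: Robinson annulation in which the more substituted enolate adds to the enone anti to the neighbouring CH2OBn group (C10 methyl cis to C11) and the intramolecular aldol condensation of the 1,5-diketone closes ring A.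

Step 3
Reactants: 9
Product: 11 9β-(benzyloxymethyl)-7α-isopropenyl-4,4,10β-trimethyl-Δ5-octalin-3-one, via 4-monomethyl Δ5-3-ketone 10 (not isolated)
Conditions: KOtBu (2.5 equiv), t-BuOH/THF, 25 °C; MeI, 0 → 25 °C
Reagents that add atoms: iodomethane, CI
Why: Twofold α-alkylation of the extended dienolate at C4 with deconjugation (the standard gem-dimethylation of Δ4-3-ketones) moves the alkene to C5=C6 and creates no new stereocentre.

Step 4
Reactants: 11
Product: 13 7α-acetoxy-9β-(benzyloxymethyl)-4,4,10β-trimethyl-Δ5-octalin-3-one, via α-methoxy hydroperoxide 12 (not isolated)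
Conditions: O3, CH2Cl2/MeOH, −78 °C (to first excess); then Ac2O, Et3N, DMAP (cat.), 0 → 40 °C
Reagents that add atoms: ozone, [O-][O+]=O; methanol, CO
Why: Ozone cleaves the unhindered 1,1-disubstituted alkene in preference to the Δ5 alkene flanked by two quaternary carbons, and acetylation of the methoxy hydroperoxide triggers a Criegee rearrangement in which C7 migrates to oxygen with retention.

Step 5
Reactants: 13
Product: 15 9β-(benzyloxymethyl)-4,4,10β-trimethyl-Δ5-octalin-7α-ol, via 7α-hydroxy hydrazone 14 (not isolated)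
Conditions: N2H4·H2O, KOH, diethylene glycol, 130 → 200 °C
Reagents that add atoms: none
Why: Wolff–Kishner (Huang–Minlon) reduction removes the C3 carbonyl through its hydrazone while hot KOH cleaves the acetate; the benzyl ether, the hindered alkene and the allylic alkoxide are inert to base.

Step 6
Reactants: 15
Product: 16 9β-(benzyloxymethyl)-4,4,10β-trimethyl-Δ5-octalin-7-one
Conditions: Dess–Martin periodinane, NaHCO3, CH2Cl2, 25 °C
Reagents that add atoms: none
Why: Dess–Martin oxidation of the allylic alcohol gives the Δ5-7-ketone and deliberately erases the C7 centre (wrong, α) so that it can be reset in step 9.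

Step 7
Reactants: 16
Product: 18 11-(benzyloxy)-8α-methyl-4,4,10β-trimethyl-Δ5-octalin-7-one (8βH-drim-5-en-7-one), via lithium dienolate 17 (not isolated)
Conditions: LiN(iPr)2 (1.1 equiv), THF, −78 °C; MeI, −78 → 0 °C
Reagents that add atoms: iodomethane, CI
Why: Enolate alkylation at C8, the only enolisable position because both γ-carbons are quaternary; the methyl is expected α (anti to the C10 methyl), but this centre is planarised again in step 8.

Step 8
Reactants: 18
Product: 20 11-(benzyloxy)-8α-hydroxydrim-5-en-7-one (8β-CH3), via potassium enolate 19 (not isolated)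
Conditions: KN(SiMe3)2, THF, −78 °C; 2-(phenylsulfonyl)-3-phenyloxaziridine, −78 °C; AcOH
Reagents that add atoms: 2-(phenylsulfonyl)-3-phenyloxaziridine, O=S(=O)(N1OC1c1ccccc1)c1ccccc1
Why: Davis enolate hydroxylation; the oxidant reaches the tetrasubstituted enolate from the α-face because the β-face is blocked by the axial C10 methyl, giving 8α-OH with the methyl forced β.

Step 9
Reactants: 20
Product: 21 11-(benzyloxy)drim-5-ene-7β,8α-diol
Conditions: NaBH4, CeCl3·7H2O, MeOH, −40 → 0 °C
Reagents that add atoms: none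
Why: Luche 1,2-reduction; hydride adds to C7 from the α-face, away from the axial 8β- and 10β-methyls, giving the equatorial 7β-alcohol.

Step 10
Reactants: 21
Product: 23 11-(benzyloxy)-5α-drimane-6α,7β,8α-triol, via 6α-borylated organoborane 22 (not isolated)
Conditions: BH3·THF (6 equiv), THF, 0 → 40 °C; then 3 M NaOH, 30% H2O2, 0 → 25 °C
Reagents that add atoms: hydrogen peroxide, OO
Why: Hydroboration–oxidation; syn addition from the α-face (anti to the allylic 7β-oxygen and to the C10 and 4β methyls) with boron on the less substituted C6 sets 5α-H (trans-decalin) and, after retentive oxidation, 6α-OH.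

Step 11
Reactants: 23
Product: 24 11-(benzyloxy)-6α,7β,8α-tris(triethylsilyloxy)-5α-drimane
Conditions: Et3SiOTf (5 equiv), 2,6-lutidine, CH2Cl2, −40 → 25 °C
Reagents that add atoms: triethylsilyl trifluoromethanesulfonate, CC[Si](CC)(CC)OS(=O)(=O)C(F)(F)F
Why: Exhaustive silylation with the silyl triflate also caps the tertiary C8 alcohol, which removes the retro-aldol pathway of the later β-hydroxy aldehyde.

Step 12
Reactants: 24
Product: 25 6α,7β,8α-tris(triethylsilyloxy)-5α-drimane-11-ol
Conditions: H2 (1 atm), Pd/C (10%), EtOAc, 25 °C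
Reagents that add atoms: none
Why: Hydrogenolysis of the benzyl ether; no alkene is left in the molecule and silyl ethers survive neutral conditions.

Step 13
Reactants: 25
Product: 26 6α,7β,8α-tris(triethylsilyloxy)-5α-drimane-11-al
Conditions: Dess–Martin periodinane, NaHCO3, CH2Cl2, 0 → 25 °C
Reagents that add atoms: none
Why: Dess–Martin oxidation of the primary alcohol under buffered conditions; the equatorial 9β-aldehyde is also the thermodynamic epimer, so C9 is secure.

**Side chain (steps 14–21)**

Step 14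
Reactants: 27 L-serine
Product: 28 (S)-glyceric acid
Conditions: NaNO2, aq. H2SO4, 0 → 25 °C
Reagents that add atoms: water, O
Why: Diazotisation of the α-amino acid proceeds with net retention (double inversion through the α-lactone), so the (S)-centre that becomes C14 is taken from the chiral pool.

Step 15
Reactants: 28
Product: 29 methyl (S)-2,2-dimethyl-1,3-dioxolane-4-carboxylate
Conditions: 2,2-dimethoxypropane, MeOH, p-TsOH (cat.), 25 °C
Reagents that add atoms: 2,2-dimethoxypropane, COC(C)(C)OC; methanol, CO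
Why: One-pot acid-catalysed acetonide formation and Fischer esterification, which do not touch the stereocentre.

Step 16
Reactants: 29
Product: 30 (S)-N-methoxy-N,2,2-trimethyl-1,3-dioxolane-4-carboxamide
Conditions: MeNH(OMe)·HCl, i-PrMgCl, THF, −20 → 0 °C; H2O
Reagents that add atoms: N,O-dimethylhydroxylamine hydrochloride, CNOC.Cl
Why: Weinreb amide formation by aminolysis of the ester with the magnesium amide at low temperature, without epimerisation.

Step 17
Reactants: 30
Product: 31 (S)-1-(2,2-dimethyl-1,3-dioxolan-4-yl)ethan-1-one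
Conditions: MeMgBr, THF, 0 °C; H2O
Reagents that add atoms: methylmagnesium bromide, C[Mg]Br
Why: Grignard addition to the Weinreb amide stops at the chelated tetrahedral adduct, which gives the methyl ketone on work-up.

Step 18
Reactants: 31
Product: 32 (R)-2,2-dimethyl-4-(prop-1-en-2-yl)-1,3-dioxolane
Conditions: Ph3PCH3Br, KN(SiMe3)2, THF, −78 → 0 °C
Reagents that add atoms: methyltriphenylphosphonium bromide, C[P+](c1ccccc1)(c1ccccc1)c1ccccc1.[Br-]
Why: Wittig methylenation, run cold with a slight deficit of base to limit enolisation of the α-alkoxy ketone (the descriptor changes to R only through CIP priorities).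

Step 19
Reactants: 32
Product: 33 2-[(4R)-2,2-dimethyl-1,3-dioxolan-4-yl]prop-2-en-1-ol
Conditions: SeO2 (0.3 equiv), t-BuOOH, CH2Cl2, 25 °C
Reagents that add atoms: selenium dioxide, O=[Se]=O; tert-butyl hydroperoxide, CC(C)(C)OO
Why: SeO2-catalysed allylic oxidation (ene reaction then [2,3]-shift) attacks the methyl group of the 1,1-disubstituted alkene in preference to the hindered methine, leaving the stereocentre untouched.

Step 20
Reactants: 33
Product: 34 (4R)-4-(3-bromoprop-1-en-2-yl)-2,2-dimethyl-1,3-dioxolane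
Conditions: CBr4, PPh3, 2,6-lutidine, CH2Cl2, 0 °C
Reagents that add atoms: carbon tetrabromide, BrC(Br)(Br)Br
Why: Appel bromination converts the primary allylic alcohol to the bromide under neutral conditions that the acetonide tolerates.

Step 21
Reactants: 34
Product: 35 diethyl {2-[(4R)-2,2-dimethyl-1,3-dioxolan-4-yl]prop-2-en-1-yl}phosphonate
Conditions: P(OEt)3, neat, 110 °C
Reagents that add atoms: triethyl phosphite, CCOP(OCC)OCC
Why: Michaelis–Arbuzov reaction of the reactive allylic bromide, with loss of bromoethane.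

**Coupling and deprotection (steps 22–23)**

Step 22
Reactants: 26; 35
Product: 37 (11E)-6α,7β,8α-tris(triethylsilyloxy)-14,15-O-isopropylidene-labda-11,13(16)-diene-14R,15-diol, via lithiated phosphonate 36 (not isolated)
Conditions: 35, n-BuLi, THF/HMPA, −78 °C; then 26, −78 → 25 °C
Reagents that add atoms: none
Why: Horner–Wadsworth–Emmons olefination in which the lithiated allylic phosphonate adds through its α-carbon and the adduct eliminates to the thermodynamically favoured (E)-alkene, giving the 2-substituted 1,3-diene directly.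

Step 23
Reactants: 37
Product: 38 (11E,14R)-labda-11,13(16)-diene-6α,7β,8α,14,15-pentaol (target)
Conditions: 1 M HCl/THF (1:2), 25 °C
Reagents that add atoms: none
Why: Mild acidic hydrolysis cleaves the three silyl ethers and the acetonide in one operation without touching the diene or any stereocentre.

**Compound list**
1 | (S)-(+)-carvone | CC1=CC[C@@H](CC1=O)C(C)=C | starting material
2 | benzyl chloromethyl ether | ClCOCc1ccccc1 | starting material
3 | (benzyloxymethyl)magnesium chloride | Cl[Mg]COCc1ccccc1 | intermediate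
4 | trimethylsilyl enol ether of 5 (C5=C10) | c1ccccc1COC[C@H]1C[C@H](C(C)=C)CC(O[Si](C)(C)C)=C1C | intermediate
5 | (3S,5S)-3-(benzyloxymethyl)-2-methyl-5-(prop-1-en-2-yl)cyclohexan-1-one, C2 epimers | c1ccccc1COC[C@H]1C[C@H](C(C)=C)CC(=O)C1C | intermediate
6 | methyl vinyl ketone | CC(=O)C=C | starting material
7 | (3S,5S)-3-(benzyloxymethyl)-2-methyl-2-(3-oxobutyl)-5-(prop-1-en-2-yl)cyclohexan-1-one, oxobutyl anti to CH2OBn | c1ccccc1COC[C@H]1C[C@H](C(C)=C)CC(=O)[C@]1(C)CCC(C)=O | intermediate
8 | 5-hydroxy-3-keto aldol adduct (10β-CH3, 9β-CH2OBn, 7α-isopropenyl; C5 unassigned) | c1ccccc1COC[C@H]1C[C@H](C(C)=C)CC2(O)CC(=O)CC[C@@]21C | intermediate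
9 | 9β-(benzyloxymethyl)-7α-isopropenyl-10β-methyl-Δ4-octalin-3-one | c1ccccc1COC[C@H]1C[C@H](C(C)=C)CC2=CC(=O)CC[C@@]21C | intermediate
10 | 4-monomethyl Δ5-3-ketone (C4 unassigned) | c1ccccc1COC[C@H]1C[C@H](C(C)=C)C=C2C(C)C(=O)CC[C@@]21C | intermediate
11 | 9β-(benzyloxymethyl)-7α-isopropenyl-4,4,10β-trimethyl-Δ5-octalin-3-one | c1ccccc1COC[C@H]1C[C@H](C(C)=C)C=C2C(C)(C)C(=O)CC[C@@]21C | intermediate
12 | 7α-(1-hydroperoxy-1-methoxyethyl) derivative of 11 | c1ccccc1COC[C@H]1C[C@H](C(C)(OC)OO)C=C2C(C)(C)C(=O)CC[C@@]21C | intermediate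
13 | 7α-acetoxy-9β-(benzyloxymethyl)-4,4,10β-trimethyl-Δ5-octalin-3-one | c1ccccc1COC[C@H]1C[C@H](OC(C)=O)C=C2C(C)(C)C(=O)CC[C@@]21C | intermediate
14 | C3 hydrazone of the 7α-hydroxy-3-ketone | c1ccccc1COC[C@H]1C[C@H](O)C=C2C(C)(C)C(=NN)CC[C@@]21C | intermediate
15 | 9β-(benzyloxymethyl)-4,4,10β-trimethyl-Δ5-octalin-7α-ol | c1ccccc1COC[C@H]1C[C@H](O)C=C2C(C)(C)CCC[C@@]21C | intermediate
16 | 9β-(benzyloxymethyl)-4,4,10β-trimethyl-Δ5-octalin-7-one | c1ccccc1COC[C@H]1CC(=O)C=C2C(C)(C)CCC[C@@]21C | intermediate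
17 | lithium dienolate of 16 (C7–OLi, C7=C8) | c1ccccc1COC[C@H]1C=C(O[Li])C=C2C(C)(C)CCC[C@@]21C | intermediate
18 | 11-(benzyloxy)-8α-methyl Δ5-7-ketone (8βH-drim-5-en-7-one) | c1ccccc1COC[C@H]1[C@H](C)C(=O)C=C2C(C)(C)CCC[C@@]21C | intermediate
19 | potassium enolate of 18 (C7–OK, C7=C8) | c1ccccc1COC[C@H]1C(C)=C(O[K])C=C2C(C)(C)CCC[C@@]21C | intermediate
20 | 11-(benzyloxy)-8α-hydroxydrim-5-en-7-one | c1ccccc1COC[C@H]1[C@](C)(O)C(=O)C=C2C(C)(C)CCC[C@@]21C | intermediate
21 | 11-(benzyloxy)drim-5-ene-7β,8α-diol | c1ccccc1COC[C@H]1[C@](C)(O)[C@@H](O)C=C2C(C)(C)CCC[C@@]21C | intermediate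
22 | 6α-boryl, 7,8-O-boryl organoborane | c1ccccc1COC[C@H]1[C@](C)(OB)[C@@H](OB)[C@H](B)[C@H]2C(C)(C)CCC[C@@]21C | intermediate
23 | 11-(benzyloxy)-5α-drimane-6α,7β,8α-triol | c1ccccc1COC[C@H]1[C@](C)(O)[C@@H](O)[C@H](O)[C@H]2C(C)(C)CCC[C@@]21C | intermediate
24 | 11-(benzyloxy)-6α,7β,8α-tris(triethylsilyloxy)-5α-drimane | c1ccccc1COC[C@H]1[C@](C)(O[Si](CC)(CC)CC)[C@@H](O[Si](CC)(CC)CC)[C@H](O[Si](CC)(CC)CC)[C@H]2C(C)(C)CCC[C@@]21C | intermediate
25 | 6α,7β,8α-tris(triethylsilyloxy)-5α-drimane-11-ol | OC[C@H]1[C@](C)(O[Si](CC)(CC)CC)[C@@H](O[Si](CC)(CC)CC)[C@H](O[Si](CC)(CC)CC)[C@H]2C(C)(C)CCC[C@@]21C | intermediate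
26 | 6α,7β,8α-tris(triethylsilyloxy)-5α-drimane-11-al | O=C[C@H]1[C@](C)(O[Si](CC)(CC)CC)[C@@H](O[Si](CC)(CC)CC)[C@H](O[Si](CC)(CC)CC)[C@H]2C(C)(C)CCC[C@@]21C | intermediate
27 | L-serine | N[C@@H](CO)C(=O)O | starting material
28 | (S)-glyceric acid | O[C@@H](CO)C(=O)O | intermediate
29 | methyl (S)-2,2-dimethyl-1,3-dioxolane-4-carboxylate | COC(=O)[C@@H]1COC(C)(C)O1 | intermediate
30 | (S)-N-methoxy-N,2,2-trimethyl-1,3-dioxolane-4-carboxamide | CON(C)C(=O)[C@@H]1COC(C)(C)O1 | intermediate
31 | (S)-1-(2,2-dimethyl-1,3-dioxolan-4-yl)ethan-1-one | CC(=O)[C@@H]1COC(C)(C)O1 | intermediate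
32 | (R)-2,2-dimethyl-4-(prop-1-en-2-yl)-1,3-dioxolane | C=C(C)[C@@H]1COC(C)(C)O1 | intermediate
33 | 2-[(4R)-2,2-dimethyl-1,3-dioxolan-4-yl]prop-2-en-1-ol | C=C(CO)[C@@H]1COC(C)(C)O1 | intermediate
34 | (4R)-4-(3-bromoprop-1-en-2-yl)-2,2-dimethyl-1,3-dioxolane | C=C(CBr)[C@@H]1COC(C)(C)O1 | intermediate
35 | diethyl {2-[(4R)-2,2-dimethyl-1,3-dioxolan-4-yl]prop-2-en-1-yl}phosphonate | C=C(CP(=O)(OCC)OCC)[C@@H]1COC(C)(C)O1 | intermediate
36 | α-lithiated 35 | [Li]C(C(=C)[C@@H]1COC(C)(C)O1)P(=O)(OCC)OCC | intermediate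
37 | (11E)-6α,7β,8α-tris(triethylsilyloxy)-14,15-O-isopropylidene-labda-11,13(16)-diene-14R,15-diol | C=C(/C=C/[C@H]1[C@](C)(O[Si](CC)(CC)CC)[C@@H](O[Si](CC)(CC)CC)[C@H](O[Si](CC)(CC)CC)[C@H]2C(C)(C)CCC[C@@]21C)[C@@H]1COC(C)(C)O1 | intermediate
38 | (11E,14R)-labda-11,13(16)-diene-6α,7β,8α,14,15-pentaol | C=C(/C=C/[C@H]1[C@](C)(O)[C@@H](O)[C@H](O)[C@H]2C(C)(C)CCC[C@@]21C)[C@@H](O)CO | target

**Totals**
Total step count: 23.
Longest linear sequence: 15 steps (steps 1–13, then 22 and 23); the side-chain branch is 8 steps (14–21) and joins at step 22.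

**Three steps most likely to fail, with fallbacks**

Step 2 (Robinson annulation). The Michael addition must occur at the hindered, more substituted α-carbon next to the CH2OBn-bearing centre; reaction at the CH2 side or polymerisation of the enone would cut the yield. Fallback, setting out from compound 4 (isolated from step 1 by non-aqueous work-up instead of hydrolysis): MeLi in THF cleaves the silyl enol ether to the regiodefined lithium enolate F1. This is added at −78 °C to 3-(trimethylsilyl)but-3-en-2-one (Stork–Ganem acceptor) to give the silylated Michael adduct F2, again anti to the CH2OBn group. KOH in MeOH at reflux then removes the silyl group and effects the same intramolecular aldol condensation, and the route is rejoined at compound 9.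

Step 4 (ozonolysis/Criegee rearrangement). Ozone may also attack the Δ5 alkene or the benzyl ether. Fallback, setting out from compound 11: Wolff–Kishner reduction first gives the C3-deoxygenated diene F3. OsO4 (cat.)/NaIO4 with 2,6-lutidine in dioxane/water, which is governed by sterics and touches only the isopropenyl group, gives the 7α-methyl ketone F4. Me3SiOTf/Et3N converts F4 into the conjugated silyl dienol ether F5. One equivalent of ozone at −78 °C followed by Me2S cleaves only the electron-rich enol ether double bond and delivers the Δ5-7-ketone, so the route is rejoined at compound 16.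

Step 22 (olefination). The aldehyde is flanked by two fully substituted carbons and carries a β-silyloxy group, so the basic phosphonate anion may enolise it and cause β-elimination, or add through its γ-carbon. Fallback, setting out from compounds 26 and 31: under non-basic Takai–Utimoto conditions (CrCl2, Cl2CHB(pin), LiI, THF) aldehyde 26 gives the (E)-alkenyl pinacol boronate F6. Ketone 31 is converted with KN(SiMe3)2 and PhNTf2 at −78 °C into the enol triflate F7. Suzuki–Miyaura coupling of F6 with F7 (Pd(PPh3)4 as zerovalent palladium catalyst, K3PO4, dioxane/water, 60 °C) proceeds with retention of the E geometry, and the route is rejoined at compound 37.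

**Further compounds**
F1 | step 2 | lithium enolate of 5 (C5–OLi, C5=C10) | c1ccccc1COC[C@H]1C[C@H](C(C)=C)CC(O[Li])=C1C
F2 | step 2 | (3S,5S)-3-(benzyloxymethyl)-2-methyl-2-[3-oxo-2-(trimethylsilyl)butyl]-5-(prop-1-en-2-yl)cyclohexan-1-one, side chain anti to CH2OBn | c1ccccc1COC[C@H]1C[C@H](C(C)=C)CC(=O)[C@]1(C)CC([Si](C)(C)C)C(C)=O
F3 | step 4 | 9β-(benzyloxymethyl)-7α-isopropenyl-4,4,10β-trimethyl-Δ5-octalin | c1ccccc1COC[C@H]1C[C@H](C(C)=C)C=C2C(C)(C)CCC[C@@]21C
F4 | step 4 | 7α-acetyl-9β-(benzyloxymethyl)-4,4,10β-trimethyl-Δ5-octalin | c1ccccc1COC[C@H]1C[C@H](C(C)=O)C=C2C(C)(C)CCC[C@@]21C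
F5 | step 4 | trimethylsilyl dienol ether of F4 (C7=C(OSiMe3)CH3, Δ5) | c1ccccc1COC[C@H]1CC(=C(C)O[Si](C)(C)C)C=C2C(C)(C)CCC[C@@]21C
F6 | step 22 | (E)-alkenyl pinacol boronate from 26 (C11=C12–B(pin), tris-triethylsilyl ether) | CC1(C)OB(/C=C/[C@H]2[C@](C)(O[Si](CC)(CC)CC)[C@@H](O[Si](CC)(CC)CC)[C@H](O[Si](CC)(CC)CC)[C@H]3C(C)(C)CCC[C@@]32C)OC1(C)C
F7 | step 22 | (S)-1-(2,2-dimethyl-1,3-dioxolan-4-yl)vinyl trifluoromethanesulfonate | C=C(OS(=O)(=O)C(F)(F)F)[C@@H]1COC(C)(C)O1
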